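## Structural features

The target 23 is a 4H-chromen-4-one whose benzo ring is replaced by a saturated, fully oxygenated carbocycle. A γ-pyranone ring (O1, C2, C3, C4, C4a, C8a) is fused through the C4a=C8a double bond to a six-membered ring whose other four carbons, C5 to C8, are contiguous secondary carbinols. C2 carries a two-carbon bridge to a 3-hydroxy-4-methoxyphenyl ring. The configuration is 5S,6S,7R,8S: O5/O6 are cis (erythro), O6/O7 and O7/O8 are trans (threo). The C6–C7 diol therefore has the relative and absolute sense of (R,R)-tartaric acid, and C5 and C8, the two carbinols attached to the pyranone, must be created. The fragile points are these: the C5–O bond sits on the α-carbon of a vinylogous ester and can ionise with help from O1 (epimerisation, dehydration, finally aromatisation); any pyranone enolate would expel a β-oxygen; C8a and C2 are electrophilic; the CH2 on C2 is the most acidic C–H of the finished molecule; the phenol is oxidisable. The real difficulty is to close the carbocycle onto a pyranone that tolerates neither strong base nor nucleophiles, while setting a cis relation at C5/C6 next to two trans relations. The key step exploits the fact that C8a is both the β-carbon of the vinylogous ester and the carbon α to O1. It can carry iodine and then a σ-bonded metal in the ring plane, and this sp2 nucleophile can add to a C8 aldehyde, forming C8–C8a and the C8 carbinol without touching the aromatic pyranone.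

## Logic of the disconnections

23 back to 21. The bonds cut are O5–Si, the two ketal C–O bonds on O6/O7 and the aryl O–CH2Ph bond; the ethane bridge on C2 is taken back to an E-ethene. All of these can be undone at the very end by one neutral hydrogenation followed in the same flask by dilute acid, so the polar tetraol phenol exists only in the last step. The forward step must leave the pyranone C2=C3 bond and the allylic C5–O and C8–O bonds alone, and the acid must be too weak to ionise C5.

21 back to 19. The C8–C8a bond is cut. This opens the carbocycle and removes the C8 stereocentre in one move, leaving an acyclic chain on C4a whose C6/C7 centres are held in a trans-dioxolane. The forward step needs a C8a nucleophile that is not an enolate (otherwise O5 would be lost) and must deliver O8 trans to O7.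

19 back to 15 (through 18 and 17). The C8 aldehyde is taken back to a primary silyl ether and the C8a–I bond to C8a–H. Iodine is brought in by deprotonation, and this is why the C2 bridge is kept as an alkene up to 21: with a saturated CH2 on C2 the base would remove that vinylogous α-proton instead of C8a–H. The alkene costs nothing, because the hydrogenation that removes the benzyl group also saturates it. The carbon skeleton of 19 and 21 is unchanged by this. The demands are metalation at C8a and not at C3, and cleavage of a primary silyl ether beside a secondary one.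

15 back to 13 (through 14). The O5–Si bond and the C5–H bond are cut, giving a C5 ketone. Hydride must arrive under chelation control, with zinc bridging O5 and the dioxolane oxygen O6, because that gives the 5,6-erythro alcohol required. A non-chelated, polar Felkin–Anh delivery would give the 5,6-threo epimer. The reduction must also be 1,2-selective, since C8a of 13 is a doubly activated Michael position.

13 back to 11 and 5 (through 12). C4–C4a and O1–C8a are cut. This splits the pyranone into a three-carbon acylketene unit carrying the aryl side chain and a two-carbon enaminone unit carrying the tartrate chain. The regiochemistry is fixed by polarity: the nucleophilic α-carbon of 11 becomes C4a and its amine-bearing carbon becomes C8a. The forward step requires the push–pull alkene of 11 to trap 12 faster than 12 is consumed otherwise.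

11 back to 6 (through 10, 9, 8 and 7). C8a–C4a is cut (one carbon from a formamide acetal), then C4a–C5 (methyl Grignard addition and oxidation), then the aldehyde is taken back to the mono-silylated diol 7 and to the C2-symmetric diol 6. The symmetry of 6 makes the mono-protection unambiguous and supplies C6 and C7 with the correct absolute configuration. The only demand is that the α-oxygenated centre next to each carbonyl is not epimerised; the trans-dioxolane is the thermodynamically preferred arrangement, which protects against this.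

5 back to 1 and 2. The styryl C=C is cut (vinylogous aldol condensation). Both partners are catalogue compounds, and the dioxinone is carried as a masked acylketene. The forward step needs γ-selective attack of the dienolate of 1 on 2.

## Other disconnections considered

Alternative 1: The cut removes the C4 carbonyl carbon (C4a–C4 and C4–C3) and opens O1–C2. This leaves the enol triflate A1 of a protected inosose (triflate on C4a, p-methoxybenzyl enol ether on C8a), the terminal alkyne A2 and carbon monoxide A3. In the forward key step zerovalent palladium inserts into the C4a–O bond of A1, takes up A3, and the acylpalladium is alkynylated by A2 to give the enynone A4, which contains every carbon of the target. Removal of the enol protecting group and 6-endo-dig addition of O1 to C2 would then make the pyranone.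
- In its favour: all four carbinol centres arrive preformed on the cyclitol ring, two C–C bonds form in one operation, and the reaction type is well established for alkenyl triflates.
- Against it here: the cyclitol source is meso, so enantiopure A1 needs a desymmetrisation or resolution and a five-fold differentiated protecting pattern. The enol triflate must be formed regioselectively from a ketone flanked by two oxygenated carbons, with β-elimination of O5 as a competing path. The tetrasubstituted triflate is hindered, and the p-methoxybenzyl groups must later be removed beside an electron-rich arene.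
- Comparison: on stereochemical security A1 to A4 is the better plan, since it creates no stereocentre, whereas the chosen route must make C5 and C8. On the mechanism of the C–C bond formation the two are about equal in reliability. On step economy the chosen route is expected to be shorter, because tartrate provides C6/C7 without any differentiation problem.

Alternative 2: The cut opens O1–C8a and C4a–C5 together, which unravels both rings to the acyclic ynone–diketone aldehyde A5, with C6 to C8 as a xylo-configured tribenzyloxy chain. In the forward key step the diketone enol oxygen adds 6-endo-dig to alkyne carbon C8a, and the C4a allenolate so formed adds to the C5 aldehyde, giving the bicyclic alcohol A6 in one pot.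
- In its favour: both rings and the C5 centre are made in one operation, the sugar chain supplies three centres, and uniform benzyl protection allows a single hydrogenolysis at the end.
- Against it here: A5 combines a 1,3-diketone, an ynone and an α-benzyloxy aldehyde. Epimerisation at C6, β-elimination, 5-exo closure to a furanone, and protonation of the allenolate before the aldol (after which C4a is no longer nucleophilic) all compete. The aldol is reversible, so C5 would be set under thermodynamic control, and the aldol product can dehydrate towards an aromatic chromone.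
- Comparison: on step economy and on the simplicity of the endgame A5 to A6 is the better plan. Structurally it leaves one centre to create against two in the chosen route. Mechanistically the chosen route is the more controllable, because it separates pyranone formation from carbocycle closure and closes the ring with a non-basic organochromium reagent.

Alternative 3: The cut is the C6–O bond only, with both rings intact: the 5,6-cyclic carbonate A8 goes back to the 5-O-tert-butoxycarbonyl 6,7-epoxide A7. In the forward key step a Lewis acid activates the epoxide, the carbonate carbonyl oxygen attacks C6 from the face of O5 with inversion, the tert-butyl group is lost, and A8 results with a cis-5,6 carbonate and a free C7 hydroxyl trans to O6.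
- In its favour: the cis-5,6/trans-6,7 pattern is built into the mechanism (intramolecular delivery, anti opening), the regiochemistry is decided by ring size (five-membered carbonate over six-membered), and O5/O6 come out differentiated from O7.
- Against it here: it is a late functional-group step and builds no skeleton. The enantiopure 5,8-cis-dioxygenated dihydrochromone and its face-selective epoxidation must come first, with no chiral-pool handle. A Lewis acid may also ionise the C5 carbonate, which sits at the vinylogous acetal position.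
- Comparison: for the stereocentre it sets, A7 to A8 is more predictable than the chelation-controlled reduction that sets C5 in the chosen route, and is the better on that point. Structurally it solves less, and the overall sequence is expected to be longer.

Key step: step 13

Remark: TBS is tert-butyldimethylsilyl. Compounds 2 (the benzyl ether of isovanillin) and 6 (the LiAlH4-reduced acetonide of diethyl L-tartrate) are taken as catalogue compounds. The C2 bridge is carried as the E-alkene until step 14. Locants C2 to C8a refer to the chromone numbering of 23 throughout.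

Step 1
Reactants: 1 2,2,6-trimethyl-4H-1,3-dioxin-4-one; 2 3-(benzyloxy)-4-methoxybenzaldehyde
Product: 5 6-{(E)-2-[3-(benzyloxy)-4-methoxyphenyl]ethenyl}-2,2-dimethyl-4H-1,3-dioxin-4-one, via lithium aldolate 3 (not isolated), via benzylic mesylate 4 (not isolated)
Conditions: LDA, THF, −78 °C; 2; MsCl, −78 → 0 °C; DBU, 25 °C
Reagents that add atoms: none
Why: LDA removes a proton from the C6 methyl of the vinylogous ester 1 and the dienolate adds through its γ-carbon to 2 (vinylogous aldol). In-situ mesylation and base-induced elimination across the acidic γ-CH2 should give the conjugated E-alkene (aldol condensation).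

Step 2
Reactants: 6 [(4S,5S)-2,2-dimethyl-1,3-dioxolane-4,5-diyl]dimethanol
Product: 7 [(4S,5S)-5-(TBS-oxymethyl)-2,2-dimethyl-1,3-dioxolan-4-yl]methanol
Conditions: NaH (1.0 equiv), THF, 0 °C; TBSCl (1.0 equiv)
Reagents that add atoms: tert-butyldimethylsilyl chloride, CC(C)(C)[Si](C)(C)Cl
Why: Mono-deprotonation of the C2-symmetric diol gives a poorly soluble mono-alkoxide that is silylated once (mono-silylation of symmetric diols). Either hydroxyl gives the same product.

Step 3
Reactants: 7 [(4S,5S)-5-(TBS-oxymethyl)-2,2-dimethyl-1,3-dioxolan-4-yl]methanol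
Product: 8 (4R,5S)-5-(TBS-oxymethyl)-2,2-dimethyl-1,3-dioxolane-4-carbaldehyde
Conditions: Dess–Martin periodinane, NaHCO3, CH2Cl2, 0 → 25 °C
Reagents that add atoms: none
Why: Dess–Martin oxidation of the primary alcohol under buffered, non-basic conditions. The α-centre is safe because the trans-dioxolane is the more stable arrangement.

Step 4
Reactants: 8 (4R,5S)-5-(TBS-oxymethyl)-2,2-dimethyl-1,3-dioxolane-4-carbaldehyde
Product: 9 1-[(4S,5S)-5-(TBS-oxymethyl)-2,2-dimethyl-1,3-dioxolan-4-yl]ethan-1-ol (both carbinol epimers)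
Conditions: MeMgBr, THF, −78 °C
Reagents that add atoms: methylmagnesium bromide, C[Mg]Br
Why: Grignard addition to the aldehyde. The new carbinol centre is destroyed in step 5, so its configuration is irrelevant.

Step 5
Reactants: 9 1-[(4S,5S)-5-(TBS-oxymethyl)-2,2-dimethyl-1,3-dioxolan-4-yl]ethan-1-ol
Product: 10 1-[(4R,5S)-5-(TBS-oxymethyl)-2,2-dimethyl-1,3-dioxolan-4-yl]ethan-1-one
Conditions: Dess–Martin periodinane, NaHCO3, CH2Cl2, 25 °C
Reagents that add atoms: none
Why: Dess–Martin oxidation of the secondary alcohol to the methyl ketone. Silyl ether and acetonide are inert.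

Step 6
Reactants: 10 1-[(4R,5S)-5-(TBS-oxymethyl)-2,2-dimethyl-1,3-dioxolan-4-yl]ethan-1-one
Product: 11 (2E)-3-(dimethylamino)-1-[(4R,5S)-5-(TBS-oxymethyl)-2,2-dimethyl-1,3-dioxolan-4-yl]prop-2-en-1-one
Conditions: Me2NCH(OMe)2 (neat), 90 °C
Reagents that add atoms: N,N-dimethylformamide dimethyl acetal, COC(OC)N(C)C
Why: Aminomethylenation of a methyl ketone with a formamide acetal. Only the CH3 group has the two protons needed to form the enamine, and the α-alkoxy methine keeps its trans-dioxolane configuration.

Step 7
Reactants: 11 (2E)-3-(dimethylamino)-1-[(4R,5S)-5-(TBS-oxymethyl)-2,2-dimethyl-1,3-dioxolan-4-yl]prop-2-en-1-one; 5 6-{(E)-2-[3-(benzyloxy)-4-methoxyphenyl]ethenyl}-2,2-dimethyl-4H-1,3-dioxin-4-one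
Product: 13 6-{(E)-2-[3-(benzyloxy)-4-methoxyphenyl]ethenyl}-3-{[(4R,5S)-5-(TBS-oxymethyl)-2,2-dimethyl-1,3-dioxolan-4-yl]carbonyl}-4H-pyran-4-one, via acylketene 12 (not isolated)
Conditions: PhMe, 110 °C, N2 sweep (5 in excess); then AcOH, 60 °C
Reagents that add atoms: none
Why: Thermal retro-[4+2] of 5 releases acetone and acylketene 12. The α-carbon of the enaminone attacks the ketene carbon (C4–C4a), the enol oxygen closes onto the aminomethine carbon (O1–C8a) and dimethylamine is lost (acylketene annulation of enamines to 4-pyranones). The acid finish drives off reversibly added amine.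

Step 8
Reactants: 13 6-{(E)-2-[3-(benzyloxy)-4-methoxyphenyl]ethenyl}-3-{[(4R,5S)-5-(TBS-oxymethyl)-2,2-dimethyl-1,3-dioxolan-4-yl]carbonyl}-4H-pyran-4-one
Product: 14 6-{(E)-2-[3-(benzyloxy)-4-methoxyphenyl]ethenyl}-3-{(S)-hydroxy[(4S,5S)-5-(TBS-oxymethyl)-2,2-dimethyl-1,3-dioxolan-4-yl]methyl}-4H-pyran-4-one (C5/C6 erythro)
Conditions: Zn(BH4)2, Et2O–THF, −78 → −30 °C
Reagents that add atoms: none
Why: Chelation-controlled reduction of an α-alkoxy ketone. Zinc bridges the C5 carbonyl oxygen and the dioxolane oxygen on C6, and hydride enters from the face away from C7, which should give the 5,6-erythro (5S) alcohol. The reagent reduces conjugated ketones in the 1,2 sense and leaves the vinylogous ester carbonyl C4 alone.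

Step 9
Reactants: 14 6-{(E)-2-[3-(benzyloxy)-4-methoxyphenyl]ethenyl}-3-{(S)-hydroxy[(4S,5S)-5-(TBS-oxymethyl)-2,2-dimethyl-1,3-dioxolan-4-yl]methyl}-4H-pyran-4-one
Product: 15 6-{(E)-2-[3-(benzyloxy)-4-methoxyphenyl]ethenyl}-3-{(S)-(TBS-oxy)[(4R,5S)-5-(TBS-oxymethyl)-2,2-dimethyl-1,3-dioxolan-4-yl]methyl}-4H-pyran-4-one
Conditions: TBSOTf, 2,6-lutidine, CH2Cl2, −78 → 0 °C
Reagents that add atoms: tert-butyldimethylsilyl trifluoromethanesulfonate, CC(C)(C)[Si](C)(C)OS(=O)(=O)C(F)(F)F
Why: Silylation of a hindered secondary alcohol with the silyl triflate and a hindered base. No base strong enough to touch the pyranone is present.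

Step 10
Reactants: 15 6-{(E)-2-[3-(benzyloxy)-4-methoxyphenyl]ethenyl}-3-{(S)-(TBS-oxy)[(4R,5S)-5-(TBS-oxymethyl)-2,2-dimethyl-1,3-dioxolan-4-yl]methyl}-4H-pyran-4-one
Product: 17 6-{(E)-2-[3-(benzyloxy)-4-methoxyphenyl]ethenyl}-2-iodo-3-{(S)-(TBS-oxy)[(4R,5S)-5-(TBS-oxymethyl)-2,2-dimethyl-1,3-dioxolan-4-yl]methyl}-4H-pyran-4-one, via heteroarylzinc amide 16 (not isolated)
Conditions: TMP2Zn·2MgCl2·2LiCl (1.1 equiv), THF, −30 → 25 °C; then I2, −20 °C
Reagents that add atoms: iodine, II
Why: Directed zincation of a 4-pyranone followed by iodolysis. MgCl2 bound to the C4 carbonyl makes the C–H α to O1 (C8a) the most acidic ring proton, and with the C2 bridge still an alkene there is no lateral sp3 C–H to compete. The mild zinc amide tolerates silyl ethers, acetonide and benzyl ether.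

Step 11
Reactants: 17 6-{(E)-2-[3-(benzyloxy)-4-methoxyphenyl]ethenyl}-2-iodo-3-{(S)-(TBS-oxy)[(4R,5S)-5-(TBS-oxymethyl)-2,2-dimethyl-1,3-dioxolan-4-yl]methyl}-4H-pyran-4-one
Product: 18 6-{(E)-2-[3-(benzyloxy)-4-methoxyphenyl]ethenyl}-3-{(S)-(TBS-oxy)[(4R,5S)-5-(hydroxymethyl)-2,2-dimethyl-1,3-dioxolan-4-yl]methyl}-2-iodo-4H-pyran-4-one
Conditions: CSA (0.2 equiv), MeOH–CH2Cl2 (1:1), 0 °C
Reagents that add atoms: none
Why: Acid-catalysed methanolysis removes the unhindered primary silyl ether much faster than the secondary one flanked by the pyranone and the dioxolane (selective desilylation). The internal trans-acetonide should survive brief cold acid.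

Step 12
Reactants: 18 6-{(E)-2-[3-(benzyloxy)-4-methoxyphenyl]ethenyl}-3-{(S)-(TBS-oxy)[(4R,5S)-5-(hydroxymethyl)-2,2-dimethyl-1,3-dioxolan-4-yl]methyl}-2-iodo-4H-pyran-4-one
Product: 19 (4R,5R)-5-[(S)-(TBS-oxy)(6-{(E)-2-[3-(benzyloxy)-4-methoxyphenyl]ethenyl}-2-iodo-4-oxo-4H-pyran-3-yl)methyl]-2,2-dimethyl-1,3-dioxolane-4-carbaldehyde
Conditions: Dess–Martin periodinane, NaHCO3, CH2Cl2, 0 → 25 °C
Reagents that add atoms: none
Why: Dess–Martin oxidation is neutral and free of nucleophiles, so the vinylogous acyl iodide at C8a and the α-alkoxy aldehyde centre C7 are not disturbed.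

Step 13
Reactants: 19 (4R,5R)-5-[(S)-(TBS-oxy)(6-{(E)-2-[3-(benzyloxy)-4-methoxyphenyl]ethenyl}-2-iodo-4-oxo-4H-pyran-3-yl)methyl]-2,2-dimethyl-1,3-dioxolane-4-carbaldehyde
Product: 21 (5S,6R,7S,8S)-2-{(E)-2-[3-(benzyloxy)-4-methoxyphenyl]ethenyl}-5-(TBS-oxy)-8-hydroxy-6,7-(isopropylidenedioxy)-5,6,7,8-tetrahydro-4H-chromen-4-one (trans-fused acetonide; C5 to C8 arranged as in 23), via alkenylchromium dichloride 20 (not isolated)
Conditions: CrCl2 (6 equiv), NiCl2 (0.05 equiv), degassed DMF, 25 °C, 0.005 M; aq. NH4Cl
Reagents that add atoms: none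
Why: CrCl2 reduces NiCl2 to zerovalent nickel, which inserts into the C8a–I bond; the alkenyl group passes to trivalent chromium to give 20, and its C8a–Cr bond adds to the C8 aldehyde (Nozaki–Hiyama–Kishi reaction). The closest known reaction type is the intramolecular coupling of β-iodoenones and other alkenyl iodides with aldehydes. The carbocycle closes in a 6-exo-trig mode. C8 is controlled by the ring being formed: the trans-dioxolane forces O6 and O7 equatorial on the half-chair, and the aldehyde oxygen must stay bound to the chromium leaving C8a, so it lies near the pyranone plane (pseudo-equatorial) and O8 should emerge trans to O7 (8S). The step needs insertion at C–I in the presence of the styrene and the benzyl ether, which the nickel/chromium couple leaves alone. It needs absence of β-elimination, which is secured because the nucleophile is a σ-organochromium in the ring plane and not an enolate. It needs cyclisation to win over dimerisation, which high dilution and a low nickel loading secure.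

Step 14
Reactants: 21 (5S,6R,7S,8S)-2-{(E)-2-[3-(benzyloxy)-4-methoxyphenyl]ethenyl}-5-(TBS-oxy)-8-hydroxy-6,7-(isopropylidenedioxy)-5,6,7,8-tetrahydro-4H-chromen-4-one
Product: 23 (5S,6S,7R,8S)-5,6,7,8-tetrahydroxy-2-[2-(3-hydroxy-4-methoxyphenyl)ethyl]-5,6,7,8-tetrahydro-4H-chromen-4-one, via silyl ether acetonide 22 (not isolated)
Conditions: H2 (1 atm), Pd/C, THF, 25 °C; filter; then 2 M aq. HCl, 25 °C
Reagents that add atoms: none
Why: Palladium on carbon saturates the styryl double bond and cleaves the aryl benzyl ether while the vinylogous-ester C2=C3 bond resists (the classical hydrogenation of 2-styrylchromones). Dilute aqueous acid then hydrolyses the strained trans-fused acetonide and the silyl ether without an external nucleophile other than water.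

## Compound list

1 | 2,2,6-trimethyl-4H-1,3-dioxin-4-one | CC1=CC(=O)OC(C)(C)O1 | starting material
2 | 3-(benzyloxy)-4-methoxybenzaldehyde | COc1ccc(C=O)cc1OCc1ccccc1 | starting material
3 | lithium 1-[3-(benzyloxy)-4-methoxyphenyl]-2-(2,2-dimethyl-4-oxo-4H-1,3-dioxin-6-yl)ethan-1-olate (racemic, not isolated) | COc1ccc(C([O-])CC2=CC(=O)OC(C)(C)O2)cc1OCc1ccccc1.[Li+] | intermediate
4 | 1-[3-(benzyloxy)-4-methoxyphenyl]-2-(2,2-dimethyl-4-oxo-4H-1,3-dioxin-6-yl)ethyl methanesulfonate (racemic, not isolated) | COc1ccc(C(OS(C)(=O)=O)CC2=CC(=O)OC(C)(C)O2)cc1OCc1ccccc1 | intermediate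
5 | 6-{(E)-2-[3-(benzyloxy)-4-methoxyphenyl]ethenyl}-2,2-dimethyl-4H-1,3-dioxin-4-one | COc1ccc(/C=C/C2=CC(=O)OC(C)(C)O2)cc1OCc1ccccc1 | intermediate
6 | [(4S,5S)-2,2-dimethyl-1,3-dioxolane-4,5-diyl]dimethanol (2,3-O-isopropylidene-L-threitol) | OC[C@@H]1OC(C)(C)O[C@H]1CO | starting material
7 | [(4S,5S)-5-(TBS-oxymethyl)-2,2-dimethyl-1,3-dioxolan-4-yl]methanol | OC[C@@H]1OC(C)(C)O[C@H]1CO[Si](C)(C)C(C)(C)C | intermediate
8 | (4R,5S)-5-(TBS-oxymethyl)-2,2-dimethyl-1,3-dioxolane-4-carbaldehyde | O=C[C@@H]1OC(C)(C)O[C@H]1CO[Si](C)(C)C(C)(C)C | intermediate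
9 | 1-[(4S,5S)-5-(TBS-oxymethyl)-2,2-dimethyl-1,3-dioxolan-4-yl]ethan-1-ol (carbinol epimers) | CC(O)[C@@H]1OC(C)(C)O[C@H]1CO[Si](C)(C)C(C)(C)C | intermediate
10 | 1-[(4R,5S)-5-(TBS-oxymethyl)-2,2-dimethyl-1,3-dioxolan-4-yl]ethan-1-one | CC(=O)[C@@H]1OC(C)(C)O[C@H]1CO[Si](C)(C)C(C)(C)C | intermediate
11 | (2E)-3-(dimethylamino)-1-[(4R,5S)-5-(TBS-oxymethyl)-2,2-dimethyl-1,3-dioxolan-4-yl]prop-2-en-1-one | CN(C)/C=C/C(=O)[C@@H]1OC(C)(C)O[C@H]1CO[Si](C)(C)C(C)(C)C | intermediate
12 | (4E)-5-[3-(benzyloxy)-4-methoxyphenyl]-3-oxopenta-1,4-dien-1-one (acylketene, not isolated) | COc1ccc(/C=C/C(=O)C=C=O)cc1OCc1ccccc1 | intermediate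
13 | 6-{(E)-2-[3-(benzyloxy)-4-methoxyphenyl]ethenyl}-3-{[(4R,5S)-5-(TBS-oxymethyl)-2,2-dimethyl-1,3-dioxolan-4-yl]carbonyl}-4H-pyran-4-one | COc1ccc(/C=C/c2cc(=O)c(co2)C(=O)[C@@H]3OC(C)(C)O[C@H]3CO[Si](C)(C)C(C)(C)C)cc1OCc1ccccc1 | intermediate
14 | 6-{(E)-2-[3-(benzyloxy)-4-methoxyphenyl]ethenyl}-3-{(S)-hydroxy[(4S,5S)-5-(TBS-oxymethyl)-2,2-dimethyl-1,3-dioxolan-4-yl]methyl}-4H-pyran-4-one | COc1ccc(/C=C/c2cc(=O)c(co2)[C@H](O)[C@@H]3OC(C)(C)O[C@H]3CO[Si](C)(C)C(C)(C)C)cc1OCc1ccccc1 | intermediate
15 | 6-{(E)-2-[3-(benzyloxy)-4-methoxyphenyl]ethenyl}-3-{(S)-(TBS-oxy)[(4R,5S)-5-(TBS-oxymethyl)-2,2-dimethyl-1,3-dioxolan-4-yl]methyl}-4H-pyran-4-one | COc1ccc(/C=C/c2cc(=O)c(co2)[C@H](O[Si](C)(C)C(C)(C)C)[C@@H]3OC(C)(C)O[C@H]3CO[Si](C)(C)C(C)(C)C)cc1OCc1ccccc1 | intermediate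
16 | C8a-zincated 15, the (2,2,6,6-tetramethylpiperidin-1-yl)zinc derivative (not isolated) | COc1ccc(/C=C/c2cc(=O)c(c([Zn]N4C(C)(C)CCCC4(C)C)o2)[C@H](O[Si](C)(C)C(C)(C)C)[C@@H]3OC(C)(C)O[C@H]3CO[Si](C)(C)C(C)(C)C)cc1OCc1ccccc1 | intermediate
17 | 6-{(E)-2-[3-(benzyloxy)-4-methoxyphenyl]ethenyl}-2-iodo-3-{(S)-(TBS-oxy)[(4R,5S)-5-(TBS-oxymethyl)-2,2-dimethyl-1,3-dioxolan-4-yl]methyl}-4H-pyran-4-one | COc1ccc(/C=C/c2cc(=O)c(c(I)o2)[C@H](O[Si](C)(C)C(C)(C)C)[C@@H]3OC(C)(C)O[C@H]3CO[Si](C)(C)C(C)(C)C)cc1OCc1ccccc1 | intermediate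
18 | 6-{(E)-2-[3-(benzyloxy)-4-methoxyphenyl]ethenyl}-3-{(S)-(TBS-oxy)[(4R,5S)-5-(hydroxymethyl)-2,2-dimethyl-1,3-dioxolan-4-yl]methyl}-2-iodo-4H-pyran-4-one | COc1ccc(/C=C/c2cc(=O)c(c(I)o2)[C@H](O[Si](C)(C)C(C)(C)C)[C@@H]3OC(C)(C)O[C@H]3CO)cc1OCc1ccccc1 | intermediate
19 | (4R,5R)-5-[(S)-(TBS-oxy)(6-{(E)-2-[3-(benzyloxy)-4-methoxyphenyl]ethenyl}-2-iodo-4-oxo-4H-pyran-3-yl)methyl]-2,2-dimethyl-1,3-dioxolane-4-carbaldehyde | COc1ccc(/C=C/c2cc(=O)c(c(I)o2)[C@H](O[Si](C)(C)C(C)(C)C)[C@@H]3OC(C)(C)O[C@H]3C=O)cc1OCc1ccccc1 | intermediate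
20 | C8a dichlorochromium derivative of 19 (trivalent chromium, not isolated) | COc1ccc(/C=C/c2cc(=O)c(c([Cr](Cl)Cl)o2)[C@H](O[Si](C)(C)C(C)(C)C)[C@@H]3OC(C)(C)O[C@H]3C=O)cc1OCc1ccccc1 | intermediate
21 | (5S,6R,7S,8S)-2-{(E)-2-[3-(benzyloxy)-4-methoxyphenyl]ethenyl}-5-(TBS-oxy)-8-hydroxy-6,7-(isopropylidenedioxy)-5,6,7,8-tetrahydro-4H-chromen-4-one | COc1ccc(/C=C/c2cc(=O)c3c(o2)[C@@H](O)[C@@H]4OC(C)(C)O[C@H]4[C@H]3O[Si](C)(C)C(C)(C)C)cc1OCc1ccccc1 | intermediate
22 | (5S,6R,7S,8S)-5-(TBS-oxy)-8-hydroxy-2-[2-(3-hydroxy-4-methoxyphenyl)ethyl]-6,7-(isopropylidenedioxy)-5,6,7,8-tetrahydro-4H-chromen-4-one (not isolated) | COc1ccc(CCc2cc(=O)c3c(o2)[C@@H](O)[C@@H]4OC(C)(C)O[C@H]4[C@H]3O[Si](C)(C)C(C)(C)C)cc1O | intermediate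
23 | (5S,6S,7R,8S)-5,6,7,8-tetrahydroxy-2-[2-(3-hydroxy-4-methoxyphenyl)ethyl]-5,6,7,8-tetrahydro-4H-chromen-4-one | COc1ccc(CCc2cc(=O)c3c(o2)[C@@H](O)[C@H](O)[C@@H](O)[C@H]3O)cc1O | target

## Step count and least certain steps

Total step count: 14. Longest linear sequence: 13 steps (6 to 23, steps 2 to 14).

Step 13 (key step). The most likely failure is poor facial selectivity at C8. An open, Felkin-type approach anti to the C7–O7 bond prefers the aldehyde rotamer with pseudo-axial oxygen, which gives the 7,8-cis epimer, and nothing but the chromium-bound geometry opposes it. Protonolysis of the C8a–Cr bond before ring closure is the second risk. Fallback: setting out from 19, the coupling is run as planned and the 8-epi alcohol F1 is taken on. It is oxidised with Dess–Martin periodinane to the C8 ketone F2, which is reduced with NaBH4/CeCl3·7H2O in MeOH at −78 °C. Axial hydride delivery on the half-chair should place O8 equatorial, trans to O7, so C8 is set by a ring-ketone reduction instead of by the C–C bond formation. The route is rejoined at 21.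

Step 8. The most likely failure is poor facial selectivity: zinc may bridge O5 and the pyranone oxygen O4 instead of O5 and O6, which leaves a Felkin-type delivery and the 5,6-threo epimer. Conjugate hydride addition at C8a is the second risk, because C8a is activated by two carbonyl groups. Fallback: setting out from 13, the ketone is reduced under non-chelating 1,2-selective conditions (NaBH4, CeCl3·7H2O, MeOH, −78 °C) to the 5-epi alcohol F3. Its C5 centre is inverted by Mitsunobu esterification (4-nitrobenzoic acid, PPh3, diisopropyl azodicarboxylate) to the 4-nitrobenzoate F4, and methanolysis (K2CO3, MeOH) rejoins the route at 14.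

Step 7. The most likely failure is loss of the acylketene before the weakly nucleophilic push–pull alkene of 11 can trap it, through capture by the liberated dimethylamine or through dimerisation. Reversible amine addition at C8a of 13 can also hold the product in a ring-opened form. Fallback (stepwise ionic assembly of the same bonds), setting out from 10:
- The lithium enolate of 10 (LDA) is acetylated with N-acetylimidazole to the 1,3-diketone F5.
- Me2NCH(OMe)2 aminomethylenates the central carbon of F5 to give the enaminodione F6.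
- In a side line, 2 is condensed with malonic acid (pyridine, piperidine) to the cinnamic acid F7, and oxalyl chloride converts it into the acid chloride F8.
- The kinetic enolate of the acetyl CH3 of F6 (LiHMDS, −78 °C) is C-acylated with F8 to the triketone enamine F9.
- Trifluoroacetic acid work-up lets the enol oxygen close onto the aminomethine carbon with loss of dimethylamine, rejoining the route at 13.

Step 10. The most likely failure is metalation at the wrong ring position. If the amide base is steered by the C4 carbonyl instead of by MgCl2 activation, zinc goes to C3 and iodination follows there; incomplete zincation of the hindered C8a–H is the second risk. Fallback: setting out from 14, the iodination is moved ahead of the silylation. LiTMP (2.5 equiv, THF, −78 °C) first forms the C5 lithium alkoxide, which holds the second equivalent of base next to C8a–H (alkoxide-directed lithiation). Iodine then gives the iodo alcohol F10, and TBSOTf/2,6-lutidine rejoins the route at 17.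

## Further compounds

F1 | step 13 | (5S,6R,7S,8R)-2-{(E)-2-[3-(benzyloxy)-4-methoxyphenyl]ethenyl}-5-(TBS-oxy)-8-hydroxy-6,7-(isopropylidenedioxy)-5,6,7,8-tetrahydro-4H-chromen-4-one (C8 epimer of 21) | COc1ccc(/C=C/c2cc(=O)c3c(o2)[C@H](O)[C@@H]4OC(C)(C)O[C@H]4[C@H]3O[Si](C)(C)C(C)(C)C)cc1OCc1ccccc1
F2 | step 13 | C8 ketone of F1: 2-{(E)-2-[3-(benzyloxy)-4-methoxyphenyl]ethenyl}-5-(TBS-oxy)-6,7-(isopropylidenedioxy)-6,7-dihydro-4H-chromene-4,8(5H)-dione, C5 to C7 as in 21 | COc1ccc(/C=C/c2cc(=O)c3c(o2)C(=O)[C@@H]4OC(C)(C)O[C@H]4[C@H]3O[Si](C)(C)C(C)(C)C)cc1OCc1ccccc1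
F3 | step 8 | 6-{(E)-2-[3-(benzyloxy)-4-methoxyphenyl]ethenyl}-3-{(R)-hydroxy[(4S,5S)-5-(TBS-oxymethyl)-2,2-dimethyl-1,3-dioxolan-4-yl]methyl}-4H-pyran-4-one (C5 epimer of 14) | COc1ccc(/C=C/c2cc(=O)c(co2)[C@@H](O)[C@@H]3OC(C)(C)O[C@H]3CO[Si](C)(C)C(C)(C)C)cc1OCc1ccccc1
F4 | step 8 | 4-nitrobenzoate of 14 (C5 configured as in 14) | COc1ccc(/C=C/c2cc(=O)c(co2)[C@H](OC(=O)c4ccc(cc4)[N+](=O)[O-])[C@@H]3OC(C)(C)O[C@H]3CO[Si](C)(C)C(C)(C)C)cc1OCc1ccccc1
F5 | step 7 | 1-[(4R,5S)-5-(TBS-oxymethyl)-2,2-dimethyl-1,3-dioxolan-4-yl]butane-1,3-dione | CC(=O)CC(=O)[C@@H]1OC(C)(C)O[C@H]1CO[Si](C)(C)C(C)(C)C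
F6 | step 7 | 2-[(dimethylamino)methylidene]-1-[(4R,5S)-5-(TBS-oxymethyl)-2,2-dimethyl-1,3-dioxolan-4-yl]butane-1,3-dione | CN(C)C=C(C(C)=O)C(=O)[C@@H]1OC(C)(C)O[C@H]1CO[Si](C)(C)C(C)(C)C
F7 | step 7 | (2E)-3-[3-(benzyloxy)-4-methoxyphenyl]prop-2-enoic acid | COc1ccc(/C=C/C(O)=O)cc1OCc1ccccc1
F8 | step 7 | (2E)-3-[3-(benzyloxy)-4-methoxyphenyl]prop-2-enoyl chloride | COc1ccc(/C=C/C(Cl)=O)cc1OCc1ccccc1
F9 | step 7 | (6E)-7-[3-(benzyloxy)-4-methoxyphenyl]-2-[(dimethylamino)methylidene]-1-[(4R,5S)-5-(TBS-oxymethyl)-2,2-dimethyl-1,3-dioxolan-4-yl]hept-6-ene-1,3,5-trione | COc1ccc(/C=C/C(=O)CC(=O)C(=CN(C)C)C(=O)[C@@H]2OC(C)(C)O[C@H]2CO[Si](C)(C)C(C)(C)C)cc1OCc1ccccc1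
F10 | step 10 | 6-{(E)-2-[3-(benzyloxy)-4-methoxyphenyl]ethenyl}-3-{(S)-hydroxy[(4S,5S)-5-(TBS-oxymethyl)-2,2-dimethyl-1,3-dioxolan-4-yl]methyl}-2-iodo-4H-pyran-4-one | COc1ccc(/C=C/c2cc(=O)c(c(I)o2)[C@H](O)[C@@H]3OC(C)(C)O[C@H]3CO[Si](C)(C)C(C)(C)C)cc1OCc1ccccc1
A1 | alternative 1 | enol triflate of the protected inosose (triflate on C4a, p-methoxybenzyl enol ether on C8a, 5,6-O-cyclohexylidene, 7,8-di-O-p-methoxybenzyl) | O=S(=O)(OC2=C(OCc3ccc(OC)cc3)[C@@H](OCc3ccc(OC)cc3)[C@H](OCc3ccc(OC)cc3)[C@@H](OC56CCCCC6)[C@H]2O5)C(F)(F)F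
A2 | alternative 1 | 4-[3-(benzyloxy)-4-methoxyphenyl]but-1-yne | COc1ccc(CCC#C)cc1OCc1ccccc1
A3 | alternative 1 | carbon monoxide | [C-]#[O+]
A4 | alternative 1 | β-alkoxy enynone, product of the carbonylative coupling | COc1ccc(CCC#CC(=O)C2=C(OCc3ccc(OC)cc3)[C@@H](OCc3ccc(OC)cc3)[C@H](OCc3ccc(OC)cc3)[C@@H](OC56CCCCC6)[C@H]2O5)cc1OCc1ccccc1
A5 | alternative 2 | acyclic ynone–1,3-diketone aldehyde with the xylo-configured tribenzyloxy chain C8–C6 and the C5 aldehyde | COc1ccc(CCC(=O)CC(=O)C#C[C@@H](OCc2ccccc2)[C@H](OCc2ccccc2)[C@@H](OCc2ccccc2)C=O)cc1OCc1ccccc1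
A6 | alternative 2 | 6,7,8-tribenzyl ether of the aryl benzyl ether of the target | COc1ccc(CCc2cc(=O)c3c(o2)[C@@H](OCc4ccccc4)[C@H](OCc4ccccc4)[C@@H](OCc4ccccc4)[C@H]3O)cc1OCc1ccccc1
A7 | alternative 3 | 5-O-tert-butoxycarbonyl 8-O-TBS 6,7-epoxide (epoxide anti to O5 and O8) of the aryl benzyl ether | COc1ccc(CCc2cc(=O)c3c(o2)[C@@H](O[Si](C)(C)C(C)(C)C)[C@@H]4O[C@@H]4[C@H]3OC(=O)OC(C)(C)C)cc1OCc1ccccc1
A8 | alternative 3 | 5,6-cyclic carbonate with free C7 hydroxyl | COc1ccc(CCc2cc(=O)c3c(o2)[C@@H](O[Si](C)(C)C(C)(C)C)[C@H](O)[C@@H](OC4=O)[C@H]3O4)cc1OCc1ccccc1
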